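The numbers in the tables come from a simulation with made-up constants, and the scatter is random.

Freeze what changes slowly, the making of target and the amount of partner, and the two flasks asked about can be reckoned around one number: the half-life of target against partner.

| flask | substrate | coupling partner | remark | time |
|---|---|---|---|---|
| Wednesday's | 0.036 M (in portions, 2) | 0.47 equiv | run made earlier; portions every 15 min |  |
| Monday's | 0.036 M (in portions, 2) | 0.71 equiv | run made earlier; portions every 15 min |  |
| zeta | 0.036 M (in portions, 2) | 0.950 equiv | the portions of substrate follow each other after 15 min, the first at the start | 15 h |
| delta | 0.036 M (in portions, 2) | 0.950 equiv | the portions of substrate follow each other after 15 min, the first at the start | 5.0 h |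

| Wednesday's: time / h | Wednesday's: target / % | Monday's: time / h | Monday's: target / % |
|---|---|---|---|
| 0.833 | 2.0 | 0.500 | 0 |
| 1.50 | 4.1 | 0.667 | 0 |
| 2.50 | 7.5 | 1.00 | 1.4 |
| 3.00 | 11.7 | 1.50 | 3.8 |
| 4.00 | 16.0 | 2.50 | 7.9 |
| 5.00 | 24.1 | 4.00 | 14.9 |
| 6.00 | 27.1 | 6.00 | 22.3 |

(readings scatter by 1 percentage point)



* which of the two there is more of at the end, zeta (target / over-reaction product)
* which of the two there is more of at the end, delta (target / over-reaction product)
* target at the end, in percent of the substrate charged, zeta
* target at the end, in percent of the substrate charged, delta

With just the main step, target climbs in a straight line after a lag. Monday's last zero stands at 0.667 h, and its last reading gives a slope of 0.0418 h⁻¹, as a fraction of the charge, so this line reaches 18.1 % in delta and 59.9 % in zeta.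

But Wednesday's run, with less partner, ends 4.8 percentage points above Monday's, so add one step: partner turns target into over-reaction product. With partner frozen at its charge this loss is pseudo-first-order, and its rate goes with the equivalents. Each run's last reading is then what was made minus the loss rate times the area under its curve. These areas, in fraction of the charge times hours, are 0.730 h for Wednesday's run and 0.617 h for Monday's. Equal making in both runs gives, as a reading, 1.44 h as the half-life of target against partner at 0.950 equiv, and a making of 0.0833 h⁻¹, again as a fraction of the charge. Target now closes half its distance to a plateau in each half-life, and that plateau, making over loss rate, is 17.4 %. So this reckoning puts delta at 15.2 % and zeta at the plateau. What was made minus target puts over-reaction product at 20.9 % in delta, and ahead of target in zeta as well.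

The rest pulls both ways: spent partner raises the plateau, while this making would use up the charge in 12.0 h, sooner than zeta's 15 h, which lowers it. The reckoning stays at the plateau.

The forecast, taking the reaction as “roughly zero order in partner”, gives 38 % for zeta, where this reckoning differs, and 15 % for delta, with target ahead in zeta and target ahead in delta.

Zeta gives 24.9 % target and 43.0 % over-reaction product, delta 15.2 % and 9.13 %.

    substrate ⇌ intermediate A (K = 1.20, k = 7.10 h⁻¹)
    substrate → intermediate B (k = 0.700 h⁻¹)
    coupling partner + intermediate B ⇌ intermediate C (K = 44.0 M⁻¹, k = 11.0 M⁻¹ h⁻¹)
    coupling partner + intermediate C ⇌ intermediate D (K = 21.0 M⁻¹, k = 0.680 M⁻¹ h⁻¹)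
    intermediate B → target (k = 0.190 h⁻¹)
    substrate → decomposition product (k = 1.70 × 10⁻⁴ h⁻¹)
    coupling partner + target → over-reaction product (k = 9.70 M⁻¹ h⁻¹)

Delta's target meets the reckoning, but its over-reaction product stands below the balance and behind target, so the balance's order for delta fails, and zeta's target stands above the plateau. Zeta's time is 10.4 carried half-lives, and its target is made and used at a ratio of 0.995. Scaling the half-life with the partner's concentration to a second flask, zeta's recipe at 0.022 M of substrate with the equivalents and the time held, gives a plateau of 28.4 %, and that flask holds 32.5 % of target. Yet zeta is not at rest: at ten times the time, 150 h, its target has sunk to 5.94 % and its over-reaction product has risen to 94.0 %.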